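Intermediate leaves faster towards decomposed reagent than towards product, so for elm and larch we ask how much substrate has gone in and what share of it can come out as product.

    substrate + partner → intermediate (k1 = 29 /M/s)
    intermediate → product (k2 = 0.029 /s)
    intermediate → decomposed reagent (k3 = 0.075 /s)

- elm: substrate 2.0 mM; partner 2.40 mM; time 30 s
- larch: substrate 2.0 mM; partner 4.80 mM; time 30 s

- which of these there is most of at the end, counted by the substrate in it, elm (product / substrate / intermediate)
- which of these there is most of at the end, counted by the substrate in it, larch (product / substrate / intermediate)
- amount of the one of these that there is most of at the end, in percent of the substrate charged, elm
- amount of the one of these that there is most of at the end, in percent of the substrate charged, larch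

We carry the product share, the rate constant of the product step over the sum of both constants on intermediate, 27.9%; this is the selectivity of the branch. Both steps are first order in intermediate, so the share holds at every moment, and product stands at the share times the substrate that has gone and is no longer intermediate.

By hand, the first step is second order with both reagents running down, which leaves 28.6% of the substrate in elm and 5.30% in larch. The ceiling on product is therefore 19.9% in elm, less than the substrate left, and 26.4% in larch, more than the substrate left. Intermediate lives 9.62 s on average, a third of the run, so we expect some of the substrate gone to stand as intermediate at the end and product to stay under its ceiling. We commit to substrate in elm and to product in larch, though we have not reckoned how much intermediate stands at the end.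

The forecast gave substrate at 29% (25% to 33%) for elm and product at 23% (19% to 27%) for larch, reasoning that “the larger excess consumes nearly all the substrate”.

The simulation gives substrate at 28.6% in elm and product at 22.9% in larch. Larch still holds 12.7% as intermediate at 30.0 s, and taking that off the substrate gone, the share returns 22.9% product. The neighbour of elm with 4.1 mM of partner ends with 8.94% substrate and 13.5% intermediate, so the share gives 21.6%, and that flask holds 21.6% product.

The numbers of this flask are assumed; the result is computed.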